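**Plan**
- Retrosynthesis cuts the acyl–oxygen bond of the allylic 4-hydroxycinnamate first. It then cuts ring A at C1'–C2' and C5'–C6', then the C3'–CH2 bond and the carbonyl–ethynyl bond.
- The feature that allows this: ring A holds O–C2'–C3'(CH2R)–C4'–O plus C5'H, the four carbons of methyl acetoacetate alkylated at its central carbon. Next to it sit C1'(acyl) and C6'H, the two alkyne carbons of a terminal ynone.
- Forward: the alkylated 1-methoxy-1,3-bis(trimethylsilyloxy)diene (four steps) and the aryl enynone (three steps) are made separately. Ring A, the only ring built, is closed by [4+2] cycloaddition and aromatisation; 4'-O-silylation, release of the chain alcohol, esterification and global desilylation follow.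
- Stereochemistry: there are no stereocentres. The E-trisubstituted alkene comes from the palladium-catalysed 1,4-opening of isoprene monoxide; both E-disubstituted alkenes are bought with the cinnamyl starting materials.
- Protecting groups: phenols are carried as triisopropylsilyl (TIPS) ethers and the chain alcohol as a tert-butyldimethylsilyl (TBS) ether, so that acid frees the alcohol alone and fluoride frees the phenols at the end.

Key step: step 8

Assumption: the enol ether geometry of 5 and the ketene acetal geometry of 6 are not controlled and do not matter, because both carbons become arene carbons of ring A; one isomer is drawn for each.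

**Route**

Step 1
Reactants: 1 methyl acetoacetate; 2 2-methyl-2-vinyloxirane
Product: 3 methyl (4E)-2-acetyl-6-hydroxy-5-methylhex-4-enoate (racemic at C2)
Conditions: Pd(PPh3)4 (3 mol %), 1 in excess (2 equiv), THF, 0 °C → rt
Reagents that add atoms: none
Why: Tsuji–Trost allylic alkylation under neutral conditions, in which zerovalent palladium opens the vinyl epoxide to a π-allyl alkoxide that deprotonates the keto ester, and attack at the unsubstituted allyl terminus should give the 1,4-adduct mainly as the E alkene (any Z isomer removed by chromatography), the excess of 1 suppressing double allylation.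

Step 2
Reactants: 3 methyl (4E)-2-acetyl-6-hydroxy-5-methylhex-4-enoate
Product: 4 methyl (4E)-2-acetyl-6-(tert-butyldimethylsilyloxy)-5-methylhex-4-enoate
Conditions: TBSCl, imidazole, CH2Cl2, 0 °C → rt
Reagents that add atoms: tert-butyldimethylsilyl chloride (TBSCl), CC(C)(C)[Si](C)(C)Cl
Why: Standard imidazole-mediated silylation of a primary allylic alcohol, which is far faster than O-silylation of the weakly enolised α-substituted keto ester.

Step 3
Reactants: 4 methyl (4E)-2-acetyl-6-(tert-butyldimethylsilyloxy)-5-methylhex-4-enoate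
Product: 5 methyl (4E)-6-(tert-butyldimethylsilyloxy)-5-methyl-2-[1-(trimethylsilyloxy)ethylidene]hex-4-enoate
Conditions: TMSCl, Et3N, toluene, rt, 2–3 d; filtration of the salt under argon, crude used
Reagents that add atoms: trimethylsilyl chloride (TMSCl), C[Si](C)(C)Cl
Why: Soft enolisation and O-silylation of a β-keto ester with amine and chlorosilane, the usual first stage in making 1,3-bis(silyloxy)dienes and known for 2-alkyl acetoacetates, gives the conjugated silyl enol ether.

Step 4
Reactants: 5 methyl (4E)-6-(tert-butyldimethylsilyloxy)-5-methyl-2-[1-(trimethylsilyloxy)ethylidene]hex-4-enoate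
Product: 6 1-methoxy-2-[(2E)-4-(tert-butyldimethylsilyloxy)-3-methylbut-2-en-1-yl]-1,3-bis(trimethylsilyloxy)buta-1,3-diene
Conditions: LiN(i-Pr)2 (LDA), THF, −78 °C; TMSCl, −78 °C → rt; non-aqueous work-up (hexane, filtration under argon), used at once
Reagents that add atoms: trimethylsilyl chloride (TMSCl), C[Si](C)(C)Cl
Why: Kinetic γ-deprotonation of the β-silyloxy enoate at its methyl group gives the extended ester dienolate, which is trapped on oxygen by the chlorosilane (vinylogous enolate O-silylation), the standard second stage of the bis(silyl enol ether) synthesis.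

Step 5
Reactants: 7 (E)-4-hydroxycinnamaldehyde
Product: 8 (E)-4-(triisopropylsilyloxy)cinnamaldehyde
Conditions: TIPSCl, imidazole, DMF, rt
Reagents that add atoms: triisopropylsilyl chloride (TIPSCl), CC(C)[Si](Cl)(C(C)C)C(C)C
Why: Routine phenol silylation; the aryl TIPS ether tolerates the Grignard addition, the oxidation, the cycloaddition and the later acidic desilylation.

Step 6
Reactants: 8 (E)-4-(triisopropylsilyloxy)cinnamaldehyde
Product: 9 (E)-1-[4-(triisopropylsilyloxy)phenyl]pent-1-en-4-yn-3-ol (racemic)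
Conditions: HC≡CMgBr, THF, −78 → 0 °C; sat. aq. NH4Cl
Reagents that add atoms: ethynylmagnesium bromide, C#C[Mg]Br
Why: Grignard 1,2-addition to an enal, which is strongly preferred over conjugate addition; the carbinol centre is racemic and is removed in the next step.

Step 7
Reactants: 9 (E)-1-[4-(triisopropylsilyloxy)phenyl]pent-1-en-4-yn-3-ol
Product: 10 (E)-1-[4-(triisopropylsilyloxy)phenyl]pent-1-en-4-yn-3-one
Conditions: activated MnO2 (excess), CH2Cl2, rt; product kept cold and used promptly
Reagents that add atoms: none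
Why: MnO2 oxidation of a secondary alcohol that is both allylic and propargylic, which is mild enough to leave the sensitive terminal ynone and the E alkene intact.

Step 8
Reactants: 6 1-methoxy-2-[(2E)-4-(tert-butyldimethylsilyloxy)-3-methylbut-2-en-1-yl]-1,3-bis(trimethylsilyloxy)buta-1,3-diene; 10 (E)-1-[4-(triisopropylsilyloxy)phenyl]pent-1-en-4-yn-3-one
Product: 13 (E)-1-{3-[(2E)-4-(tert-butyldimethylsilyloxy)-3-methylbut-2-en-1-yl]-2,4-dihydroxyphenyl}-3-[4-(triisopropylsilyloxy)phenyl]prop-2-en-1-one, via cyclohexadiene cycloadduct 11 (not isolated), via bis(trimethylsilyl) aryl ether 12 (not isolated)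
Conditions: 6 (1.5 equiv), toluene, rt → 70 °C; then 0.1 M aq. HCl–THF, 0 °C, 15 min
Reagents that add atoms: none
Why: The electron-rich diene 6, with its largest HOMO coefficient at the terminal CH2, attacks the unsubstituted β-carbon of the ynone and the ketene acetal carbon then bonds to the acyl-bearing α-carbon, either in one asynchronous Diels–Alder event or as a Mukaiyama–Michael addition followed by closure of the allenyl silyl enol ether onto the silyloxycarbenium ion; this is the known Diels–Alder benzannulation of 1-alkoxy-1,3-bis(silyloxy)-1,3-dienes with acetylenic ketones and esters to resorcinols. Ring A is the only ring closed, a six-membered carbocycle formed by [4+2] cycloaddition (in the stepwise picture by the second C–C bond, between the ketene acetal carbon and the ynone α-carbon). Cycloadduct 11 is a cyclohexa-1,4-diene with a mixed methyl trimethylsilyl ketal; 1,4-elimination of methanol aromatises it to 12, and the brief dilute acid cleaves only the two labile aryl–O–SiMe3 bonds, leaving the aryl TIPS ether and the primary TBS ether. No stereocentre survives, since the quaternary ketal carbon of 11 becomes an arene carbon and both E alkenes are spectators. The step needs regioselectivity (acyl group next to the former ketene acetal carbon) and site selectivity (alkyne, not the styryl alkene or the carbonyl); the first follows from the matched polarisation of diene and ynone, the second from the much higher reactivity of the unhindered ketone-activated terminal alkyne over the β-aryl enone and from the absence of a Lewis acid that would trigger carbonyl addition. Because the side chain sits on the central carbon of the acetoacetate unit, it ends between the two oxygens without any regiochemical choice on an arene.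

Step 9
Reactants: 13 (E)-1-{3-[(2E)-4-(tert-butyldimethylsilyloxy)-3-methylbut-2-en-1-yl]-2,4-dihydroxyphenyl}-3-[4-(triisopropylsilyloxy)phenyl]prop-2-en-1-one
Product: 14 (E)-1-{3-[(2E)-4-(tert-butyldimethylsilyloxy)-3-methylbut-2-en-1-yl]-2-hydroxy-4-(triisopropylsilyloxy)phenyl}-3-[4-(triisopropylsilyloxy)phenyl]prop-2-en-1-one
Conditions: TIPSCl (1.1 equiv), imidazole, DMF, 0 °C → rt
Reagents that add atoms: triisopropylsilyl chloride (TIPSCl), CC(C)[Si](Cl)(C(C)C)C(C)C
Why: Regioselective phenol silylation: the 4'-hydroxyl para to the ketone is acidic and free, whereas the 2'-hydroxyl is held in a hydrogen bond to the carbonyl and flanked on both sides, as is usual for 2,4-dihydroxyaryl ketones.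

Step 10
Reactants: 14 (E)-1-{3-[(2E)-4-(tert-butyldimethylsilyloxy)-3-methylbut-2-en-1-yl]-2-hydroxy-4-(triisopropylsilyloxy)phenyl}-3-[4-(triisopropylsilyloxy)phenyl]prop-2-en-1-one
Product: 15 (E)-1-{2-hydroxy-3-[(2E)-4-hydroxy-3-methylbut-2-en-1-yl]-4-(triisopropylsilyloxy)phenyl}-3-[4-(triisopropylsilyloxy)phenyl]prop-2-en-1-one
Conditions: camphorsulfonic acid (0.1 equiv), MeOH–CH2Cl2 (1:1), 0 °C
Reagents that add atoms: none
Why: Acid-catalysed methanolysis removes a primary alkyl TBS ether selectively, because the weakly basic, hindered aryl TIPS ethers are far slower to cleave under acid, and the conditions are too mild to ionise the allylic alcohol or close the 2'-hydroxy enone.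

Step 11
Reactants: 16 (E)-4-hydroxycinnamic acid
Product: 18 (E)-4-(triisopropylsilyloxy)cinnamic acid, via silyl ester 17 (not isolated)
Conditions: TIPSCl (2.2 equiv), imidazole, DMF, rt; then K2CO3, THF–MeOH–H2O, 0 °C; 1 M aq. HCl to pH 3
Reagents that add atoms: triisopropylsilyl chloride (TIPSCl), CC(C)[Si](Cl)(C(C)C)C(C)C
Why: Exhaustive silylation followed by selective hydrolysis of the silyl ester, which is far more labile to mild aqueous carbonate than the aryl TIPS ether, is the standard way to O-silylated hydroxycinnamic acids.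

Step 12
Reactants: 15 (E)-1-{2-hydroxy-3-[(2E)-4-hydroxy-3-methylbut-2-en-1-yl]-4-(triisopropylsilyloxy)phenyl}-3-[4-(triisopropylsilyloxy)phenyl]prop-2-en-1-one; 18 (E)-4-(triisopropylsilyloxy)cinnamic acid
Product: 19 tris(triisopropylsilyl) ether of isogemichalcone B (silylated at the 4'-, 4- and cinnamate 4-oxygens)
Conditions: 18 (1.1 equiv), DCC, DMAP (cat.), CH2Cl2, 0 °C → rt
Reagents that add atoms: none
Why: Steglich esterification acylates the unhindered primary allylic alcohol much faster than the chelated, doubly flanked 2'-hydroxyl, the only other free hydroxyl present.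

Step 13
Reactants: 19 tris(triisopropylsilyl) ether of isogemichalcone B
Product: 20 isogemichalcone B
Conditions: n-Bu4NF (TBAF)–AcOH (1:1, 4 equiv), THF, 0 °C → rt
Reagents that add atoms: none
Why: Fluoride cleaves the three aryl silyl ethers through the strong Si–F bond, and buffering with acetic acid keeps the phenols protonated so that neither flavanone closure of the 2'-hydroxy enone nor attack on the allylic ester should occur.

**Compound list**

1 | methyl acetoacetate | COC(=O)CC(C)=O | starting material
2 | 2-methyl-2-vinyloxirane (isoprene monoxide) | CC1(C=C)CO1 | starting material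
3 | methyl (4E)-2-acetyl-6-hydroxy-5-methylhex-4-enoate (racemic) | COC(=O)C(C(C)=O)C/C=C(\C)CO | intermediate
4 | methyl (4E)-2-acetyl-6-(tert-butyldimethylsilyloxy)-5-methylhex-4-enoate (racemic) | COC(=O)C(C(C)=O)C/C=C(\C)CO[Si](C)(C)C(C)(C)C | intermediate
5 | methyl (4E)-6-(tert-butyldimethylsilyloxy)-5-methyl-2-[1-(trimethylsilyloxy)ethylidene]hex-4-enoate (enol ether drawn Z) | C/C(O[Si](C)(C)C)=C(\C/C=C(\C)CO[Si](C)(C)C(C)(C)C)C(=O)OC | intermediate
6 | 1-methoxy-2-[(2E)-4-(tert-butyldimethylsilyloxy)-3-methylbut-2-en-1-yl]-1,3-bis(trimethylsilyloxy)buta-1,3-diene (one ketene acetal geometry drawn) | C=C(O[Si](C)(C)C)/C(=C(/OC)O[Si](C)(C)C)C/C=C(\C)CO[Si](C)(C)C(C)(C)C | intermediate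
7 | (E)-4-hydroxycinnamaldehyde | O=C/C=C/c1ccc(O)cc1 | starting material
8 | (E)-4-(triisopropylsilyloxy)cinnamaldehyde | O=C/C=C/c1ccc(O[Si](C(C)C)(C(C)C)C(C)C)cc1 | intermediate
9 | (E)-1-[4-(triisopropylsilyloxy)phenyl]pent-1-en-4-yn-3-ol (racemic) | C#CC(O)/C=C/c1ccc(O[Si](C(C)C)(C(C)C)C(C)C)cc1 | intermediate
10 | (E)-1-[4-(triisopropylsilyloxy)phenyl]pent-1-en-4-yn-3-one | C#CC(=O)/C=C/c1ccc(O[Si](C(C)C)(C(C)C)C(C)C)cc1 | intermediate
11 | (E)-1-{5-[(2E)-4-(tert-butyldimethylsilyloxy)-3-methylbut-2-en-1-yl]-6-methoxy-4,6-bis(trimethylsilyloxy)cyclohexa-1,4-dien-1-yl}-3-[4-(triisopropylsilyloxy)phenyl]prop-2-en-1-one (racemic, not isolated) | COC1(O[Si](C)(C)C)C(C/C=C(\C)CO[Si](C)(C)C(C)(C)C)=C(O[Si](C)(C)C)CC=C1C(=O)/C=C/c1ccc(O[Si](C(C)C)(C(C)C)C(C)C)cc1 | intermediate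
12 | (E)-1-{3-[(2E)-4-(tert-butyldimethylsilyloxy)-3-methylbut-2-en-1-yl]-2,4-bis(trimethylsilyloxy)phenyl}-3-[4-(triisopropylsilyloxy)phenyl]prop-2-en-1-one (not isolated) | C/C(=C\Cc1c(O[Si](C)(C)C)ccc(C(=O)/C=C/c2ccc(O[Si](C(C)C)(C(C)C)C(C)C)cc2)c1O[Si](C)(C)C)CO[Si](C)(C)C(C)(C)C | intermediate
13 | (E)-1-{3-[(2E)-4-(tert-butyldimethylsilyloxy)-3-methylbut-2-en-1-yl]-2,4-dihydroxyphenyl}-3-[4-(triisopropylsilyloxy)phenyl]prop-2-en-1-one | C/C(=C\Cc1c(O)ccc(C(=O)/C=C/c2ccc(O[Si](C(C)C)(C(C)C)C(C)C)cc2)c1O)CO[Si](C)(C)C(C)(C)C | intermediate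
14 | (E)-1-{3-[(2E)-4-(tert-butyldimethylsilyloxy)-3-methylbut-2-en-1-yl]-2-hydroxy-4-(triisopropylsilyloxy)phenyl}-3-[4-(triisopropylsilyloxy)phenyl]prop-2-en-1-one | C/C(=C\Cc1c(O[Si](C(C)C)(C(C)C)C(C)C)ccc(C(=O)/C=C/c2ccc(O[Si](C(C)C)(C(C)C)C(C)C)cc2)c1O)CO[Si](C)(C)C(C)(C)C | intermediate
15 | (E)-1-{2-hydroxy-3-[(2E)-4-hydroxy-3-methylbut-2-en-1-yl]-4-(triisopropylsilyloxy)phenyl}-3-[4-(triisopropylsilyloxy)phenyl]prop-2-en-1-one | C/C(=C\Cc1c(O[Si](C(C)C)(C(C)C)C(C)C)ccc(C(=O)/C=C/c2ccc(O[Si](C(C)C)(C(C)C)C(C)C)cc2)c1O)CO | intermediate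
16 | (E)-4-hydroxycinnamic acid | O=C(O)/C=C/c1ccc(O)cc1 | starting material
17 | triisopropylsilyl (E)-4-(triisopropylsilyloxy)cinnamate (not isolated) | O=C(O[Si](C(C)C)(C(C)C)C(C)C)/C=C/c1ccc(O[Si](C(C)C)(C(C)C)C(C)C)cc1 | intermediate
18 | (E)-4-(triisopropylsilyloxy)cinnamic acid | O=C(O)/C=C/c1ccc(O[Si](C(C)C)(C(C)C)C(C)C)cc1 | intermediate
19 | (2E)-4-{2-hydroxy-6-(triisopropylsilyloxy)-3-[(E)-3-(4-(triisopropylsilyloxy)phenyl)acryloyl]phenyl}-2-methylbut-2-en-1-yl (E)-3-[4-(triisopropylsilyloxy)phenyl]acrylate | C/C(=C\Cc1c(O[Si](C(C)C)(C(C)C)C(C)C)ccc(C(=O)/C=C/c2ccc(O[Si](C(C)C)(C(C)C)C(C)C)cc2)c1O)COC(=O)/C=C/c1ccc(O[Si](C(C)C)(C(C)C)C(C)C)cc1 | intermediate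
20 | isogemichalcone B | C/C(=C\Cc1c(O)ccc(C(=O)/C=C/c2ccc(O)cc2)c1O)COC(=O)/C=C/c1ccc(O)cc1 | target

**Step count**

Total steps: 13. Longest linear sequence: 9 (steps 1, 2, 3, 4, 8, 9, 10, 12, 13).

**Steps most likely to fail**

Step 8. The cross-conjugated enynone may be consumed by addition of the diene at its styryl terminus or carbonyl, or by oligomerisation at the temperature the tetrasubstituted diene needs. The sequence may also stall after the first C–C bond, or the primary silyl ether may be lost in the acidic work-up. The fallback sets out from 6 and returns at 14. Diene 6 is combined with the simplest terminal ynone, but-3-yn-2-one, in toluene and then treated with dilute acid. This should lead through 1-{5-[(2E)-4-(tert-butyldimethylsilyloxy)-3-methylbut-2-en-1-yl]-6-methoxy-4,6-bis(trimethylsilyloxy)cyclohexa-1,4-dien-1-yl}ethan-1-one F1 and 1-{3-[(2E)-4-(tert-butyldimethylsilyloxy)-3-methylbut-2-en-1-yl]-2,4-bis(trimethylsilyloxy)phenyl}ethan-1-one F2, neither isolated, to 1-{3-[(2E)-4-(tert-butyldimethylsilyloxy)-3-methylbut-2-en-1-yl]-2,4-dihydroxyphenyl}ethan-1-one F3. The enone is then built after the ring by Claisen–Schmidt condensation of F3 with 4-hydroxybenzaldehyde (KOH, EtOH–H2O, rt), which the alkyl TBS ether should survive, to give (E)-1-{3-[(2E)-4-(tert-butyldimethylsilyloxy)-3-methylbut-2-en-1-yl]-2,4-dihydroxyphenyl}-3-(4-hydroxyphenyl)prop-2-en-1-one F4. Silylation of its 4'- and 4-hydroxyls together (TIPSCl 2.2 equiv, imidazole, DMF) should deliver 14.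

Step 1. The π-allyl intermediate may place the methyl group instead of the CH2O group in the syn position, which erodes the E geometry; attack at the substituted terminus and double allylation may also compete. The fallback sets out from 1 and returns at 4, with the alkene geometry fixed before the C–C bond is made. Prenyl acetate is oxidised at its E-methyl group with SeO2 (cat.) and t-BuOOH in CH2Cl2 to (E)-4-hydroxy-3-methylbut-2-en-1-yl acetate F5. This is silylated (TBSCl, imidazole) to (E)-4-(tert-butyldimethylsilyloxy)-3-methylbut-2-en-1-yl acetate F6 and deacetylated (K2CO3, MeOH) to (E)-4-(tert-butyldimethylsilyloxy)-3-methylbut-2-en-1-ol F7. An Appel reaction (CBr4, PPh3, CH2Cl2, 0 °C) converts F7 into (E)-(4-bromo-2-methylbut-2-en-1-yloxy)(tert-butyl)dimethylsilane F8. SN2 alkylation of the sodium enolate of 1 (NaH, THF, 0 °C, 1 in excess) with F8 should give 4 with the geometry intact.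

Step 13. While three hindered aryl silyl ethers are removed, the liberated phenoxides may transfer or cleave the allylic ester, and the 2'-hydroxy enone may close to the flavanone under fluoride basicity. The fallback sets out from 15 and returns at 20, forming the ester last on unprotected material. The two aryl silyl ethers of 15 are removed before any ester is present (TBAF–AcOH, THF) to give (E)-1-{2,4-dihydroxy-3-[(2E)-4-hydroxy-3-methylbut-2-en-1-yl]phenyl}-3-(4-hydroxyphenyl)prop-2-en-1-one F9. Its primary allylic alcohol is then esterified with unprotected acid 16 under Mitsunobu conditions (PPh3, diisopropyl azodicarboxylate, THF, 0 °C). The carboxylic acid is by far the most acidic pronucleophile, so the phenols should stay untouched and 20 should result directly.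

**Further compounds**

F1 | step 8 | 1-{5-[(2E)-4-(tert-butyldimethylsilyloxy)-3-methylbut-2-en-1-yl]-6-methoxy-4,6-bis(trimethylsilyloxy)cyclohexa-1,4-dien-1-yl}ethan-1-one | COC1(O[Si](C)(C)C)C(C/C=C(\C)CO[Si](C)(C)C(C)(C)C)=C(O[Si](C)(C)C)CC=C1C(C)=O
F2 | step 8 | 1-{3-[(2E)-4-(tert-butyldimethylsilyloxy)-3-methylbut-2-en-1-yl]-2,4-bis(trimethylsilyloxy)phenyl}ethan-1-one | C/C(=C\Cc1c(O[Si](C)(C)C)ccc(C(C)=O)c1O[Si](C)(C)C)CO[Si](C)(C)C(C)(C)C
F3 | step 8 | 1-{3-[(2E)-4-(tert-butyldimethylsilyloxy)-3-methylbut-2-en-1-yl]-2,4-dihydroxyphenyl}ethan-1-one | C/C(=C\Cc1c(O)ccc(C(C)=O)c1O)CO[Si](C)(C)C(C)(C)C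
F4 | step 8 | (E)-1-{3-[(2E)-4-(tert-butyldimethylsilyloxy)-3-methylbut-2-en-1-yl]-2,4-dihydroxyphenyl}-3-(4-hydroxyphenyl)prop-2-en-1-one | C/C(=C\Cc1c(O)ccc(C(=O)/C=C/c2ccc(O)cc2)c1O)CO[Si](C)(C)C(C)(C)C
F5 | step 1 | (E)-4-hydroxy-3-methylbut-2-en-1-yl acetate | C/C(=C\COC(C)=O)CO
F6 | step 1 | (E)-4-(tert-butyldimethylsilyloxy)-3-methylbut-2-en-1-yl acetate | C/C(=C\COC(C)=O)CO[Si](C)(C)C(C)(C)C
F7 | step 1 | (E)-4-(tert-butyldimethylsilyloxy)-3-methylbut-2-en-1-ol | C/C(=C\CO)CO[Si](C)(C)C(C)(C)C
F8 | step 1 | (E)-(4-bromo-2-methylbut-2-en-1-yloxy)(tert-butyl)dimethylsilane | C/C(=C\CBr)CO[Si](C)(C)C(C)(C)C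
F9 | step 13 | (E)-1-{2,4-dihydroxy-3-[(2E)-4-hydroxy-3-methylbut-2-en-1-yl]phenyl}-3-(4-hydroxyphenyl)prop-2-en-1-one | C/C(=C\Cc1c(O)ccc(C(=O)/C=C/c2ccc(O)cc2)c1O)CO
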